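**Retrosynthetic overview**

1. Central-ring numbering: C1 carries the 2-(4-hydroxyphenyl)ethyl chain, C2 and C6 the 4-hydroxybenzyl groups, C3 and C5 the hydroxyls, and C4 the only ring hydrogen. The plan rests on the C3(O)–C4(H)–C5(O) resorcinol triad: C3 comes from carbon monoxide, C4 from a terminal alkyne CH, and the C5 oxygen from an ester that migrates from C6.
2. Target 16 ⇐ resorcinol monoacetate tris(methyl ether) 14, by BBr3 demethylation and methanolysis of the acetate.
3. 14 ⇐ enyne acetate 11 (ring atoms C4–C5–C6–C1–C2) + CO 12 by rhodium-catalysed [5+1] carbonylation, forming C3–C4 and C2–C3. This closes the central benzene ring, the only ring made in the route; the three anisole rings are bought.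
4. 11 ⇐ tertiary propargylic alcohol 10 ⇐ enone 8 + ethynylmagnesium bromide 9; 8 ⇐ Weinreb amide 6 + 4-methoxybenzylmagnesium chloride 7.
5. 6 ⇐ E-enoate 5 ⇐ Horner–Wadsworth–Emmons reaction of phosphonate 3 (from 1 and 2) with aldehyde 4, which sets the E geometry of the C1=C2 alkene.

Key step: step 7

Remark: the target is achiral, so 3, 10 and 11 are carried as racemates; aldehyde 4 is air- and base-sensitive and is assumed to be used freshly purified.

**Route**

Step 1
Reactants: 1 triethyl phosphonoacetate; 2 1-(2-bromoethyl)-4-methoxybenzene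
Product: 3 ethyl 2-(diethoxyphosphoryl)-4-(4-methoxyphenyl)butanoate (racemic)
Conditions: NaH, DMF, 0 °C; then 2, 60 °C (1 in excess)
Reagents that add atoms: none
Why: SN2 C-alkylation of the sodium phosphonoacetate anion by a primary bromide is standard, the soft stabilised carbanion should keep E2 loss of HBr from 2 minor, and an excess of 1 limits dialkylation.

Step 2
Reactants: 3 ethyl 2-(diethoxyphosphoryl)-4-(4-methoxyphenyl)butanoate; 4 2-(4-methoxyphenyl)acetaldehyde
Product: 5 ethyl (2E)-4-(4-methoxyphenyl)-2-[2-(4-methoxyphenyl)ethyl]but-2-enoate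
Conditions: NaH, THF, 0 °C; then 4, −78 → 0 °C
Reagents that add atoms: none
Why: The Horner–Wadsworth–Emmons olefination of an α-alkylated phosphonoacetate should be E-selective because the reversibly formed oxaphosphetane that places the ester trans to the new CH2Ar group is favoured, and adding the aldehyde cold to the preformed anion limits its enolisation (any minor Z isomer is to be removed by chromatography).

Step 3
Reactants: 5 ethyl (2E)-4-(4-methoxyphenyl)-2-[2-(4-methoxyphenyl)ethyl]but-2-enoate
Product: 6 (2E)-N-methoxy-4-(4-methoxyphenyl)-2-[2-(4-methoxyphenyl)ethyl]-N-methylbut-2-enamide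
Conditions: MeNH(OMe)·HCl, i-PrMgCl, THF, −20 → 0 °C
Reagents that add atoms: N,O-dimethylhydroxylamine hydrochloride, CNOC.Cl
Why: Direct aminolysis of the ester by the chloromagnesium amide of N,O-dimethylhydroxylamine (Weinreb amide formation) should proceed at low temperature without touching the trisubstituted alkene, whose α-substituent disfavours conjugate addition.

Step 4
Reactants: 6 (2E)-N-methoxy-4-(4-methoxyphenyl)-2-[2-(4-methoxyphenyl)ethyl]-N-methylbut-2-enamide; 7 4-methoxybenzylmagnesium chloride
Product: 8 (3E)-1,5-bis(4-methoxyphenyl)-3-[2-(4-methoxyphenyl)ethyl]pent-3-en-2-one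
Conditions: THF, −20 → 0 °C; cold sat. aq NH4Cl
Reagents that add atoms: none
Why: Grignard acylation of a Weinreb amide stops at the ketone because the chelated magnesium adduct survives until the quench, so the base-sensitive enone should only be released into cold buffered water with its E alkene intact.

Step 5
Reactants: 8 (3E)-1,5-bis(4-methoxyphenyl)-3-[2-(4-methoxyphenyl)ethyl]pent-3-en-2-one; 9 ethynylmagnesium bromide
Product: 10 (4E)-3-(4-methoxybenzyl)-6-(4-methoxyphenyl)-4-[2-(4-methoxyphenyl)ethyl]hex-4-en-1-yn-3-ol (racemic)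
Conditions: LaCl3·2LiCl (30 mol %), THF, 0 °C; sat. aq NH4Cl
Reagents that add atoms: none
Why: 1,2-Addition of an alkynyl Grignard reagent to the ketone is promoted by the lanthanum salt, which activates the carbonyl and suppresses enolisation of the benzyl ketone, and the new carbinol centre forms as a racemate, which suffices because it becomes sp2 in step 7.

Step 6
Reactants: 10 (4E)-3-(4-methoxybenzyl)-6-(4-methoxyphenyl)-4-[2-(4-methoxyphenyl)ethyl]hex-4-en-1-yn-3-ol
Product: 11 (4E)-3-(4-methoxybenzyl)-6-(4-methoxyphenyl)-4-[2-(4-methoxyphenyl)ethyl]hex-4-en-1-yn-3-yl acetate (racemic)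
Conditions: Ac2O, Et3N, DMAP (cat.), CH2Cl2, rt
Reagents that add atoms: acetic anhydride, CC(=O)OC(C)=O
Why: DMAP-catalysed acyl transfer through the N-acetylpyridinium ion should acetylate the tertiary propargylic alcohol, whose small ethynyl group leaves the hydroxyl accessible, and the basic medium avoids ionisation of the doubly activated carbinol.

Step 7
Reactants: 11 (4E)-3-(4-methoxybenzyl)-6-(4-methoxyphenyl)-4-[2-(4-methoxyphenyl)ethyl]hex-4-en-1-yn-3-yl acetate; 12 carbon monoxide
Product: 14 5-hydroxy-2,4-bis(4-methoxybenzyl)-3-[2-(4-methoxyphenyl)ethyl]phenyl acetate, via cyclohexadienone 13 (not isolated)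
Conditions: [Rh(CO)2Cl]2 (5 mol %), CO (5 atm), ClCH2CH2Cl, 80 °C
Reagents that add atoms: none
Why: The monovalent rhodium centre of [Rh(CO)2Cl]2 binds the terminal alkyne, and the acetate carbonyl oxygen attacks the internal alkyne carbon (C5 in the ring numbering of the overview), so the ester moves from C6 to C5 by 1,2-acyloxy migration and leaves a rhodium vinylcarbene at C4. This carbene, the new C5=C6 bond and the C1=C2 alkene make up a rhodatriene that should close by 6π electrocyclisation to a rhodacyclohexadiene bonded at C4 and C2; CO then inserts and C–C reductive elimination forms C3–C4 and C2–C3, closing the central six-membered ring in a formal [5+1] mode, after which dienone 13 tautomerises to the phenol. The closest known reaction type is the rhodium-catalysed [5+1] carbonylation of 3-acyloxy-1,4-enynes to resorcinol monoesters, applied here to a tertiary and more heavily substituted ester. No stereocentre is created that persists, since the racemic carbinol carbon C6 becomes sp2 and the transient C2–H centre of 13 is lost on enolisation. The step needs 1,2- and not 1,3-acyloxy migration, which the unsubstituted alkyne terminus favours, and it needs C2 to reach the metal, which the E alkene secures by turning the C2 hydrogen rather than the benzyl group inward; the CO pressure should favour insertion over Rautenstrauch-type cyclopentenone formation.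

Step 8
Reactants: 14 5-hydroxy-2,4-bis(4-methoxybenzyl)-3-[2-(4-methoxyphenyl)ethyl]phenyl acetate
Product: 16 4,6-bis(4-hydroxybenzyl)-5-[2-(4-hydroxyphenyl)ethyl]benzene-1,3-diol, via tetrahydroxy monoacetate 15 (not isolated)
Conditions: BBr3 (excess), CH2Cl2, −78 °C → rt; then MeOH, rt
Reagents that add atoms: none
Why: In this Lewis-acid ether cleavage BBr3 complexes each aryl methyl ether and bromide removes the methyl group by SN2, and the HBr formed in methanol on quenching should transesterify the aryl acetate of 15, leaving the diarylmethane and bibenzyl C–C bonds untouched.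

**Compound list**

1 | triethyl phosphonoacetate | CCOC(=O)CP(=O)(OCC)OCC | starting material
2 | 1-(2-bromoethyl)-4-methoxybenzene | COc1ccc(CCBr)cc1 | starting material
3 | ethyl 2-(diethoxyphosphoryl)-4-(4-methoxyphenyl)butanoate (racemic) | CCOC(=O)C(CCc1ccc(OC)cc1)P(=O)(OCC)OCC | intermediate
4 | 2-(4-methoxyphenyl)acetaldehyde | COc1ccc(CC=O)cc1 | starting material
5 | ethyl (2E)-4-(4-methoxyphenyl)-2-[2-(4-methoxyphenyl)ethyl]but-2-enoate | CCOC(=O)/C(CCc1ccc(OC)cc1)=C/Cc1ccc(OC)cc1 | intermediate
6 | (2E)-N-methoxy-4-(4-methoxyphenyl)-2-[2-(4-methoxyphenyl)ethyl]-N-methylbut-2-enamide | CON(C)C(=O)/C(CCc1ccc(OC)cc1)=C/Cc1ccc(OC)cc1 | intermediate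
7 | 4-methoxybenzylmagnesium chloride | COc1ccc(C[Mg]Cl)cc1 | starting material
8 | (3E)-1,5-bis(4-methoxyphenyl)-3-[2-(4-methoxyphenyl)ethyl]pent-3-en-2-one | COc1ccc(CC(=O)/C(CCc2ccc(OC)cc2)=C/Cc2ccc(OC)cc2)cc1 | intermediate
9 | ethynylmagnesium bromide | C#C[Mg]Br | starting material
10 | (4E)-3-(4-methoxybenzyl)-6-(4-methoxyphenyl)-4-[2-(4-methoxyphenyl)ethyl]hex-4-en-1-yn-3-ol (racemic) | C#CC(O)(Cc1ccc(OC)cc1)/C(CCc1ccc(OC)cc1)=C/Cc1ccc(OC)cc1 | intermediate
11 | (4E)-3-(4-methoxybenzyl)-6-(4-methoxyphenyl)-4-[2-(4-methoxyphenyl)ethyl]hex-4-en-1-yn-3-yl acetate (racemic) | C#CC(Cc1ccc(OC)cc1)(OC(C)=O)/C(CCc1ccc(OC)cc1)=C/Cc1ccc(OC)cc1 | intermediate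
12 | carbon monoxide | [C-]#[O+] | starting material
13 | 4,6-bis(4-methoxybenzyl)-5-[2-(4-methoxyphenyl)ethyl]-3-oxocyclohexa-1,5-dien-1-yl acetate (racemic, not isolated) | CC(=O)OC1=CC(=O)C(Cc2ccc(OC)cc2)C(CCc2ccc(OC)cc2)=C1Cc1ccc(OC)cc1 | intermediate
14 | 5-hydroxy-2,4-bis(4-methoxybenzyl)-3-[2-(4-methoxyphenyl)ethyl]phenyl acetate | CC(=O)Oc1cc(O)c(Cc2ccc(OC)cc2)c(CCc2ccc(OC)cc2)c1Cc1ccc(OC)cc1 | intermediate
15 | 5-hydroxy-2,4-bis(4-hydroxybenzyl)-3-[2-(4-hydroxyphenyl)ethyl]phenyl acetate (not isolated) | CC(=O)Oc1cc(O)c(Cc2ccc(O)cc2)c(CCc2ccc(O)cc2)c1Cc1ccc(O)cc1 | intermediate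
16 | 4,6-bis(4-hydroxybenzyl)-5-[2-(4-hydroxyphenyl)ethyl]benzene-1,3-diol | Oc1ccc(CCc2c(Cc3ccc(O)cc3)c(O)cc(O)c2Cc2ccc(O)cc2)cc1 | target

**Summary**

Total step count: 8. Longest linear sequence: 8 steps (1 → 3 → 5 → 6 → 8 → 10 → 11 → 14 → 16).

**Steps most likely to fail**

Step 7. The acetate may undergo 1,3-shift to an allenyl acetate, the tertiary doubly activated ester may ionise, or electrocyclisation of the crowded rhodatriene may be too slow, so that cyclopentenone formation or decomposition outruns carbonylation. The fallback gives up ring construction and decorates a preformed resorcinol ring; it sets out from 7 and comes back to the route at 16. Coupling of 7 with 3,5-dimethoxybenzyl bromide (Li2CuCl4 cat., THF, 0 °C) should give 1,3-dimethoxy-5-[2-(4-methoxyphenyl)ethyl]benzene F1. NBS (2 equiv, MeCN, 0 °C) should then brominate the two positions flanking the chain, each para to a methoxy group, to give 2,4-dibromo-1,5-dimethoxy-3-[2-(4-methoxyphenyl)ethyl]benzene F2. A second portion of 7 is transmetalated with ZnCl2 to 4-methoxybenzylzinc chloride F3. Double Negishi coupling of F2 with F3 (Pd(OAc)2, SPhos, THF, 60 °C) should give 1,5-dimethoxy-2,4-bis(4-methoxybenzyl)-3-[2-(4-methoxyphenyl)ethyl]benzene F4. BBr3 in CH2Cl2 followed by aqueous work-up removes the five methyl groups and delivers 16.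

Step 2. The arylacetaldehyde may enolise and self-condense, the new double bond may migrate under base out of conjugation with the ester into conjugation with the anisyl ring, and the E selectivity may be incomplete. The fallback forms the aryl–CH2 bond last and avoids the labile aldehyde; it sets out from 3 and comes back at 5. Horner–Wadsworth–Emmons reaction of 3 with (tert-butyldimethylsilyloxy)acetaldehyde (NaH, THF) should give ethyl (2E)-4-[(tert-butyldimethylsilyl)oxy]-2-[2-(4-methoxyphenyl)ethyl]but-2-enoate F5. TBAF in THF then frees ethyl (2E)-4-hydroxy-2-[2-(4-methoxyphenyl)ethyl]but-2-enoate F6; any Z isomer would lactonise to a butenolide and be separated. Appel bromination (CBr4, PPh3, CH2Cl2, 0 °C) gives ethyl (2E)-4-bromo-2-[2-(4-methoxyphenyl)ethyl]but-2-enoate F7. Suzuki–Miyaura coupling of F7 with 4-methoxyphenylboronic acid (Pd(PPh3)4, K2CO3, toluene, 80 °C) should deliver the aryl group to the unhindered allyl terminus and give 5.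

Step 5. The Grignard reagent may deprotonate the benzyl ketone CH2 (or the benzylic-allylic CH2) instead of adding, returning enone or its deconjugated isomer after work-up. The fallback reverses the order of the two carbonyl additions so that no α-enolisable ketone is offered to the nucleophile; it sets out from 6 and comes back at 10. Commercial lithium (trimethylsilyl)acetylide (THF, −78 → 0 °C) should convert 6 into (4E)-6-(4-methoxyphenyl)-4-[2-(4-methoxyphenyl)ethyl]-1-(trimethylsilyl)hex-4-en-1-yn-3-one F8. 1,2-Addition of 7 (THF, −78 °C; sat. aq NH4Cl) should then give (4E)-3-(4-methoxybenzyl)-6-(4-methoxyphenyl)-4-[2-(4-methoxyphenyl)ethyl]-1-(trimethylsilyl)hex-4-en-1-yn-3-ol F9 as a racemate. K2CO3 in MeOH at rt removes the silyl group to give 10.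

**Further compounds**

F1 | step 7 | 1,3-dimethoxy-5-[2-(4-methoxyphenyl)ethyl]benzene | COc1ccc(CCc2cc(OC)cc(OC)c2)cc1
F2 | step 7 | 2,4-dibromo-1,5-dimethoxy-3-[2-(4-methoxyphenyl)ethyl]benzene | COc1ccc(CCc2c(Br)c(OC)cc(OC)c2Br)cc1
F3 | step 7 | 4-methoxybenzylzinc chloride | COc1ccc(C[Zn]Cl)cc1
F4 | step 7 | 1,5-dimethoxy-2,4-bis(4-methoxybenzyl)-3-[2-(4-methoxyphenyl)ethyl]benzene | COc1ccc(CCc2c(Cc3ccc(OC)cc3)c(OC)cc(OC)c2Cc2ccc(OC)cc2)cc1
F5 | step 2 | ethyl (2E)-4-[(tert-butyldimethylsilyl)oxy]-2-[2-(4-methoxyphenyl)ethyl]but-2-enoate | CCOC(=O)/C(CCc1ccc(OC)cc1)=C/CO[Si](C)(C)C(C)(C)C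
F6 | step 2 | ethyl (2E)-4-hydroxy-2-[2-(4-methoxyphenyl)ethyl]but-2-enoate | CCOC(=O)/C(CCc1ccc(OC)cc1)=C/CO
F7 | step 2 | ethyl (2E)-4-bromo-2-[2-(4-methoxyphenyl)ethyl]but-2-enoate | CCOC(=O)/C(CCc1ccc(OC)cc1)=C/CBr
F8 | step 5 | (4E)-6-(4-methoxyphenyl)-4-[2-(4-methoxyphenyl)ethyl]-1-(trimethylsilyl)hex-4-en-1-yn-3-one | C[Si](C)(C)C#CC(=O)/C(CCc1ccc(OC)cc1)=C/Cc1ccc(OC)cc1
F9 | step 5 | (4E)-3-(4-methoxybenzyl)-6-(4-methoxyphenyl)-4-[2-(4-methoxyphenyl)ethyl]-1-(trimethylsilyl)hex-4-en-1-yn-3-ol (racemic) | C[Si](C)(C)C#CC(O)(Cc1ccc(OC)cc1)/C(CCc1ccc(OC)cc1)=C/Cc1ccc(OC)cc1
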